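Ring D bears three contiguous substituents: oxygen on C3, ring A on C2 and the ethylene bridge to ring C on C1. This oxygen/aryl/alkyl triad is the retron of a Catellani reaction, so ring D is excised from the 16-membered ring as plain 2-iodoanisole. The key step stitches it onto an open A–B–C chain that ends in a primary bromide (ring C side) and an aryl pinacolboronate (ring A side). Palladium/norbornene catalysis alkylates the single free ortho C–H, making the CH2–C1(D) bond. The boronate then takes the ipso palladium on C2(D), and the macrocycle is closed in one operation. The methoxy group blocks the other ortho site. Global demethylation finishes.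

Key step: step 6

Ring labels:
- Ring A is the phenol ring of the biaryl that carries the bridge to ring B.
- Ring B is the 4-hydroxy-3-aryloxyphenyl ring.
- Ring C is the para-phenylene ring.
- Ring D is the 1,2,3-trisubstituted phenol ring of the biaryl (C1 bridge carbon, C2 biaryl carbon, C3 oxygenated carbon).

Assumption: the target SMILES carries no stereodescriptor, so the biaryl axis is treated as configurationally undefined and no stereocontrol is planned; 4-bromo-3-iodoanisole is taken as a catalogue compound.

Step 1
Reactants: 1 tyrosol (4-(2-hydroxyethyl)phenol); 2 3-bromo-4-methoxybenzaldehyde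
Product: 3 3-[4-(2-hydroxyethyl)phenoxy]-4-methoxybenzaldehyde
Conditions: CuI (10 mol %), N,N-dimethylglycine hydrochloride (30 mol %), Cs2CO3 (2.5 equiv), 1,4-dioxane, 100 °C
Reagents that add atoms: none
Why: Ullmann-type diaryl ether coupling under ligand-accelerated copper catalysis: carbonate ionises only the phenol of 1, so the phenoxide should displace the aryl bromide of 2 while the primary alcohol and the aldehyde stay untouched.

Step 2
Reactants: 3 3-[4-(2-hydroxyethyl)phenoxy]-4-methoxybenzaldehyde
Product: 4 2-[4-(5-ethenyl-2-methoxyphenoxy)phenyl]ethanol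
Conditions: Ph3PCH3Br (2.5 equiv), KOtBu (2.4 equiv), THF, 0 °C to rt; aq NH4Cl
Reagents that add atoms: methyltriphenylphosphonium bromide, C[P+](c1ccccc1)(c1ccccc1)c1ccccc1.[Br-]
Why: Wittig methylenation: the non-stabilised ylide should turn the aldehyde into the terminal styrene, the surplus base only holding the alcohol as its alkoxide until work-up.

Step 3
Reactants: 4 2-[4-(5-ethenyl-2-methoxyphenoxy)phenyl]ethanol; 5 4-bromo-3-iodoanisole
Product: 7 2-(4-{5-[2-(2-bromo-5-methoxyphenyl)ethyl]-2-methoxyphenoxy}phenyl)ethanol, via bis(9-BBN) adduct 6 (not isolated)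
Conditions: 9-BBN-H (2.3 equiv), THF, 0 °C to rt; then 5, PdCl2(dppf) (5 mol %), 3 M aq NaOH, THF/DMF, rt to 40 °C
Reagents that add atoms: 9-borabicyclo[3.3.1]nonane (9-BBN-H), B1C2CCCC1CCC2 (its boron cage stands in 6 only)
Why: Anti-Markovnikov hydroboration of the styrene followed by B-alkyl Suzuki–Miyaura coupling: zerovalent palladium inserts far faster into the C–I than into the C–Br bond of 5, so the bridge to ring A should form with the bromide kept for step 4, and the aqueous base hydrolyses the O-boryl group.

Step 4
Reactants: 7 2-(4-{5-[2-(2-bromo-5-methoxyphenyl)ethyl]-2-methoxyphenoxy}phenyl)ethanol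
Product: 8 2-(4-{2-methoxy-5-[2-(5-methoxy-2-(4,4,5,5-tetramethyl-1,3,2-dioxaborolan-2-yl)phenyl)ethyl]phenoxy}phenyl)ethanol
Conditions: B2pin2 (1.3 equiv), PdCl2(dppf) (5 mol %), KOAc (3 equiv), 1,4-dioxane, 90 °C
Reagents that add atoms: bis(pinacolato)diboron, CC1(C)OB(OC1(C)C)B1OC(C)(C)C(C)(C)O1
Why: Miyaura borylation: the aryl bromide is the only carbon–halogen bond left, acetate is too weak a base to trigger Suzuki homocoupling, and the free alcohol is tolerated.

Step 5
Reactants: 8 boronate alcohol
Product: 9 2-[2-(2-{3-[4-(2-bromoethyl)phenoxy]-4-methoxyphenyl}ethyl)-4-methoxyphenyl]-4,4,5,5-tetramethyl-1,3,2-dioxaborolane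
Conditions: CBr4 (1.3 equiv), PPh3 (1.35 equiv), CH2Cl2, 0 °C
Reagents that add atoms: carbon tetrabromide, BrC(Br)(Br)Br
Why: Appel reaction: the primary alcohol is activated as its alkoxyphosphonium salt and displaced by bromide under neutral conditions that leave the pinacolboronate and the aryl ethers intact.

Step 6
Reactants: 9 open-chain bromide boronate; 10 2-iodoanisole
Product: 11 trimethyl ether of the target (the 16-membered macrocycle with all three phenols as methyl ethers)
Conditions: Pd(OAc)2 (10 mol %), XPhos (22 mol %), norbornene (2 equiv), K2CO3 (4 equiv), H2O (10 equiv), DMF, 60 °C; equimolar solution of 9 and 10 added by syringe pump over 16 h, final 5 mM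
Reagents that add atoms: none
Why: Catellani reaction (palladium/norbornene cooperative catalysis, ortho C–H alkylation with ipso Suzuki–Miyaura termination), a known three-component reaction type of ortho-substituted aryl iodides, primary alkyl bromides and arylboron reagents, run here with bromide and boronate at the two ends of one chain. Zerovalent palladium inserts into the C–I bond of 10, norbornene carbopalladation and C–H palladation at the single free ortho carbon (the later C1 of ring D) give an aryl–norbornyl palladacycle, and SN2-type oxidative addition of the CH2Br end of 9 to a tetravalent palladium species followed by reductive elimination makes the CH2–C1(D) bond. The now doubly ortho-substituted aryl–norbornyl palladium species expels norbornene by β-carbon elimination and leaves divalent palladium on C2(D), where the tethered boronate of ring A transmetalates and reductive elimination makes the C2(D)–C(A) biaryl bond. One ring is closed, the 16-membered macrocycle, in a [14+2] annulation mode: the fourteen-atom chain of 9 is stitched by its two ends onto the adjacent carbons C1 and C2 of ring D, both new bonds are ring bonds, and no stereocentre is formed. The step needs alkylation before aryl transfer, a single alkylation, and ring closure before chain growth: excess norbornene traps the ortho-substituted arylpalladium iodide faster than boron can, the methoxy group on C3(D) blocks the second ortho site, and slow equimolar co-addition keeps free boronate scarce and never lets the electron-rich 10 build up to arylate the palladacycle. β-Hydride loss is not expected because reductive elimination from the tetravalent palladacycle is fast, and the mild carbonate base at 60 °C limits E2 loss of HBr from the 2-arylethyl bromide.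

Step 7
Reactants: 11 trimethyl ether of the target
Product: 13 target, via tris(dibromoboryl) ether 12 (not isolated)
Conditions: BBr3 (6 equiv), CH2Cl2, −78 °C to rt; then ice/H2O
Reagents that add atoms: boron tribromide, BrB(Br)Br (its boron and bromine stand in 12 only)
Why: Lewis-acid cleavage of aryl methyl ethers with BBr3: each methoxy oxygen is borylated and demethylated by bromide at the methyl carbon, the diaryl ether has no sp3 C–O bond to cleave, and hydrolysis of 12 should release the three phenols.

Compound list
1 | tyrosol, 4-(2-hydroxyethyl)phenol | OCCc1ccc(O)cc1 | starting material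
2 | 3-bromo-4-methoxybenzaldehyde | COc1ccc(C=O)cc1Br | starting material
3 | 3-[4-(2-hydroxyethyl)phenoxy]-4-methoxybenzaldehyde | COc1ccc(C=O)cc1Oc1ccc(CCO)cc1 | intermediate
4 | 2-[4-(5-ethenyl-2-methoxyphenoxy)phenyl]ethanol | COc1ccc(C=C)cc1Oc1ccc(CCO)cc1 | intermediate
5 | 4-bromo-3-iodoanisole | COc1ccc(Br)c(I)c1 | starting material
6 | bis(9-BBN) adduct of 4 (B-alkyl at the former vinyl terminus, O-boryl at the alcohol) | COc1ccc(CCB2C3CCCC2CCC3)cc1Oc1ccc(CCOB2C3CCCC2CCC3)cc1 | intermediate
7 | 2-(4-{5-[2-(2-bromo-5-methoxyphenyl)ethyl]-2-methoxyphenoxy}phenyl)ethanol | COc1ccc(Br)c(CCc2ccc(OC)c(Oc3ccc(CCO)cc3)c2)c1 | intermediate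
8 | 2-(4-{2-methoxy-5-[2-(5-methoxy-2-(pinacolboryl)phenyl)ethyl]phenoxy}phenyl)ethanol | COc1ccc(B2OC(C)(C)C(C)(C)O2)c(CCc2ccc(OC)c(Oc3ccc(CCO)cc3)c2)c1 | intermediate
9 | 2-[2-(2-{3-[4-(2-bromoethyl)phenoxy]-4-methoxyphenyl}ethyl)-4-methoxyphenyl]-4,4,5,5-tetramethyl-1,3,2-dioxaborolane | COc1ccc(B2OC(C)(C)C(C)(C)O2)c(CCc2ccc(OC)c(Oc3ccc(CCBr)cc3)c2)c1 | intermediate
10 | 2-iodoanisole | COc1ccccc1I | starting material
11 | trimethyl ether of the target | COc1ccc2c(c1)CCc1ccc(OC)c(c1)Oc1ccc(cc1)CCc1cccc(OC)c1-2 | intermediate
12 | tris(O-dibromoboryl) derivative of the target | BrB(Br)Oc1ccc2c(c1)CCc1ccc(OB(Br)Br)c(c1)Oc1ccc(cc1)CCc1cccc(OB(Br)Br)c1-2 | intermediate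
13 | target | Oc1ccc2c(c1)CCc1ccc(O)c(c1)Oc1ccc(cc1)CCc1cccc(O)c1-2 | target

Total step count: 7. Longest linear sequence: 7 steps (from 1 and 2 to 13).

Steps most likely to fail

1. Step 6.
- What may go wrong:
  - Aryl transfer from boron to palladium before norbornene insertion and alkylation.
  - Arylation of the palladacycle by a second molecule of 10.
  - Base-induced loss of HBr from the 2-arylethyl bromide.
  - Decay of the palladacycle while the bromide is scarce.
  - Chain growth in place of ring closure.
- Fallback: a stepwise route in which the same CH2–C1(D) bond is closed by a B-alkyl Suzuki–Miyaura macrocyclisation. It sets out from 9 and comes back at 11. KOtBu in THF should eliminate HBr from 9 to the styrene boronate F1. Site-selective Suzuki–Miyaura coupling of F1 at the C–I bond of commercial 1-bromo-2-iodo-3-methoxybenzene (Pd(PPh3)4, K3PO4, dioxane/H2O, 80 °C) should give the styrene biaryl bromide F2. Hydroboration of F2 with 9-BBN-H should give the alkylborane F3. Slow addition of F3 to PdCl2(dppf) and Cs2CO3 in THF/DMF/H2O at high dilution should close the ring to 11.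

2. Step 3.
- What may go wrong: erosion of the site selectivity between C–I and C–Br with over-coupling at the bromide, and protodeboronation of the alkylborane in the aqueous base.
- Fallback: olefination and reduction in place of cross-coupling. It sets out from 3 and comes back at 7. Commercial 2-bromo-5-methoxybenzyl bromide and PPh3 (toluene, reflux) should give the phosphonium salt F4. Wittig reaction of F4 with 3 (KOtBu, THF, 0 °C to rt) should give the stilbene F5 as an E/Z mixture. Diimide (TsNHNH2, NaOAc, THF/H2O, reflux) should saturate the alkene without touching the C–Br bond and deliver 7.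

3. Step 1.
- What may go wrong: sluggish reaction at the bromide hindered by the ortho methoxy group, reductive loss of bromine, and competing O-arylation of the aliphatic alcohol at long reaction times.
- Fallback: oxidative copper coupling with the polarity of ring B reversed. It sets out from 1 and comes back at 3. Chan–Lam coupling of 1 with commercial (5-formyl-2-methoxyphenyl)boronic acid (Cu(OAc)2, pyridine, 4 Å molecular sieves, CH2Cl2, air, rt) should give 3 directly. No compound outside the list is made (F0).

Further compounds
F1 | step 6 | 2-[2-(2-{3-(4-ethenylphenoxy)-4-methoxyphenyl}ethyl)-4-methoxyphenyl]-4,4,5,5-tetramethyl-1,3,2-dioxaborolane | COc1ccc(B2OC(C)(C)C(C)(C)O2)c(CCc2ccc(OC)c(Oc3ccc(C=C)cc3)c2)c1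
F2 | step 6 | 2-bromo-2'-{2-[3-(4-ethenylphenoxy)-4-methoxyphenyl]ethyl}-4',6-dimethoxybiphenyl | COc1ccc(-c2c(Br)cccc2OC)c(CCc2ccc(OC)c(Oc3ccc(C=C)cc3)c2)c1
F3 | step 6 | B-alkyl-9-BBN adduct of F2 | COc1ccc(-c2c(Br)cccc2OC)c(CCc2ccc(OC)c(Oc3ccc(CCB4C5CCCC4CCC5)cc3)c2)c1
F4 | step 3 | (2-bromo-5-methoxybenzyl)triphenylphosphonium bromide | COc1ccc(Br)c(C[P+](c2ccccc2)(c2ccccc2)c2ccccc2)c1.[Br-]
F5 | step 3 | 2-(4-{5-[2-(2-bromo-5-methoxyphenyl)ethenyl]-2-methoxyphenoxy}phenyl)ethanol, E/Z mixture | COc1ccc(Br)c(C=Cc2ccc(OC)c(Oc3ccc(CCO)cc3)c2)c1
F0 | step 1 | none | none
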